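**Strategy.** The dihydropyran ring is treated as the dehydrated hemiketal of a tertiary C8 alcohol and a syncarpic carbonyl. In one flask, an amine-catalysed asymmetric Michael addition of syncarpic acid to a δ-hydroxy enone joins ring carbon C3' to the future isobutyl-bearing methine C4', and cyclodehydration then joins the C8 oxygen to the neighbouring ring carbon C2' (formal [4+2] annulation). It exploits the pyran ring O–C8(spiro)–C15–C4'(isobutyl)–C3'=C2', in which the C8 oxygen and carbonyl-derived C2' are 1,5-related. The precursor is a norcaryophyllane tertiary alcohol, made from caryophyllene oxide via kobusone, that carries an (E)-4-oxopent-2-enyl chain; its acetyl group activates C4' and later becomes the isopropyl end of the isobutyl group.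

Key step: step 7

**Remarks**
- Numbering: caryophyllane numbering for the bicyclo[7.2.0]undecane (C1/C9 ring fusion, C4 carries methyl C12, C5 is the carbinol, C8 the spiro carbon, C10/C11 the cyclobutane CH2 and CMe2). C15 is the exocyclic methylene carbon of 1, later the allylic CH2 on C8 and finally the pyran CH2. C4' is the isobutyl-bearing methine; C3' and C2' are the two sp2 carbons of the tetramethylcyclohexenedione ring (C2' carries the ring oxygen). The target is (1R,3Z,5S,8S,9S,4'S).
- Assumption: syncarpic acid is taken as a purchased material; if it is not, it is made in three routine steps from phloroglucinol.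
- The C5 configuration of the target is opposite to that of the C5–O bond in (−)-caryophyllene oxide, so C5 is reset by oxidation and reduction (steps 4 and 5).

**Route**

Step 1
Reactants: 1 (−)-caryophyllene oxide
Product: 3 kobusone (4,5-epoxy-15-norcaryophyllan-8-one), via ozonide 2 (not isolated)
Conditions: O3, CH2Cl2, −78 °C; then Me2S, −78 °C to rt
Reagents that add atoms: ozone, [O-][O+]=O
Why: Criegee ozonolysis cleaves the only C=C (the exocyclic C8=C15 methylene) to the C8 ketone, while the trisubstituted 4,5-epoxide is inert to ozone and masks the later ring alkene and C5 oxygen, so no stereocentre is formed or touched.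

Step 2
Reactants: 3 kobusone; 4 allylmagnesium bromide
Product: 5 (1R,4R,5R,8S,9S)-8-allyl-4,5-epoxy-15-norcaryophyllan-8-ol
Conditions: CH2=CHCH2MgBr (1.5 equiv), THF, −78 °C; aq. NH4Cl
Reagents that add atoms: allylmagnesium bromide, C=CC[Mg]Br
Why: Grignard 1,2-addition, in which the allyl group should enter the C8 carbonyl from the face away from the cyclobutane methylene C10 on the adjacent stereocentre C9 (1,2-induction), placing the new hydroxyl syn to C10 (8S), while the hindered epoxide does not react at −78 °C.

Step 3
Reactants: 5 epoxy homoallylic alcohol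
Product: 6 (1R,3Z,5R,8S,9S)-8-allyl-15-norcaryophyll-3-ene-5,8-diol
Conditions: Et2Al(TMP) (4 equiv, from Et2AlCl and lithium 2,2,6,6-tetramethylpiperidide), toluene, 0 °C; aq. potassium sodium tartrate
Reagents that add atoms: none
Why: Base-induced epoxide-to-allylic-alcohol isomerization by syn-elimination through a cyclic aluminium amide transition state, in which the amide should remove a hydrogen from C3 (the branch cis to the epoxide hydrogen) and not from the C12 methyl, the C5–O bond and hence 5R stay untouched, and the new C3=C4 bond is expected in the less strained Z geometry.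

Step 4
Reactants: 6 (3Z,5R)-diol
Product: 7 (1R,3Z,8S,9S)-8-allyl-8-hydroxy-15-norcaryophyll-3-en-5-one
Conditions: Dess–Martin periodinane (1.3 equiv), CH2Cl2, 0 °C to rt
Reagents that add atoms: none
Why: Dess–Martin oxidation can only touch the secondary allylic C5 hydroxyl (the C8 hydroxyl is tertiary), giving the conjugated Z-enone and erasing the C5 centre so that it can be reset.

Step 5
Reactants: 7 enone
Product: 8 (1R,3Z,5S,8S,9S)-8-allyl-15-norcaryophyll-3-ene-5,8-diol
Conditions: (R)-2-methyl-CBS-oxazaborolidine (20 mol %), catecholborane (2.5 equiv), toluene, −78 °C; aq. work-up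
Reagents that add atoms: none
Why: Corey–Bakshi–Shibata reduction delivers hydride under reagent control with the α-methylalkenyl arm as the large and C6H2 as the small substituent, for which the (R)-oxazaborolidine should give the 5S carbinol, and catecholborane at −78 °C leaves the terminal alkene alone.

Step 6
Reactants: 8 (3Z,5S)-diol; 9 methyl vinyl ketone
Product: 10 (1R,3Z,5S,8S,9S)-8-[(2E)-4-oxopent-2-en-1-yl]-15-norcaryophyll-3-ene-5,8-diol
Conditions: second-generation Hoveyda–Grubbs catalyst RuCl2(=CH-2-iPrOC6H4)(H2IMes) (5 mol %), methyl vinyl ketone (3 equiv), CH2Cl2, 40 °C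
Reagents that add atoms: methyl vinyl ketone, C=CC(C)=O
Why: Olefin cross-metathesis between the unhindered terminal alkene and the electron-poor enone partner gives the E-enone under thermodynamic control, the trisubstituted ring alkene being too hindered to take part, and no stereocentre is formed.

Step 7
Reactants: 10 δ-hydroxy enone; 11 syncarpic acid
Product: 14 (1R,3Z,5S,8S,9S,4'R)-4'-(2-oxopropyl) pyran (the target with CH2COCH3 in place of isobutyl), via Michael adduct 12 (not isolated), via hemiketal 13 (not isolated)
Conditions: 9-amino-9-deoxy-epi-quinine (20 mol %), CF3CO2H (40 mol %), CH2Cl2, rt; then 4 Å MS, PPTS (20 mol %), 40 °C, same flask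
Reagents that add atoms: syncarpic acid, CC1(C)C(=O)CC(=O)C(C)(C)C1=O
Why: Iminium activation of the enone by the primary amine salt lets the enol carbon C3' of syncarpic acid add to C4' (Michael addition, C3'–C4' bond); after hydrolysis of the enamine the C8 hydroxyl adds to one of the two symmetry-equivalent flanking carbonyls (C2') and the hemiketal loses water, which forms the O–C2' enol-ether bond and makes the sequence a formal [4+2] annulation. The closest known reaction type is the amine-catalysed enantioselective addition of cyclic 1,3-diones to α,β-unsaturated ketones, which normally stops at a hemiketal. The dihydropyran closes by 6-exo-trig attack of oxygen on the C2' carbonyl followed by β-elimination of water from the resulting β-hydroxy ketone unit. C4' is set under catalyst control (the quinine-derived amine is expected to lead to 4'R at this stage, the quinidine-derived pseudoenantiomer being the lever if the sense is opposite), and C8 keeps its configuration because its C–O bond is never broken. The step needs C- rather than O-alkylation of the dione, secured by the soft iminium acceptor, and ring closure through the C8 hydroxyl rather than through the side-chain ketone, secured because the latter gives only a reversible hemiketal while dehydration to the conjugated vinylogous ester is a thermodynamic sink.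

Step 8
Reactants: 14 methyl ketone; 15 methyltriphenylphosphonium bromide
Product: 16 (1R,3Z,5S,8S,9S,4'S)-4'-(2-methylprop-2-en-1-yl) pyran
Conditions: Ph3PCH3Br (3 equiv), KOtBu (2.8 equiv), THF, 0 °C to rt
Reagents that add atoms: methyltriphenylphosphonium bromide, C[P+](c1ccccc1)(c1ccccc1)c1ccccc1.[Br-]
Why: Wittig methylenation should touch only the unhindered methyl ketone, since the vinylogous ester carbonyl is deactivated and the remaining ring ketone lies between two quaternary carbons, and C4' cannot epimerize because retro-Michael cleavage is blocked once the enol ether is in place.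

Step 9
Reactants: 16 methallyl compound
Product: 17 Tomentodione P
Conditions: H2 (1 atm), RhCl(PPh3)3 (10 mol %), benzene, rt
Reagents that add atoms: none
Why: Homogeneous hydrogenation with RhCl(PPh3)3 reduces only the 1,1-disubstituted alkene and leaves the trisubstituted ring alkene and the tetrasubstituted enol ether, and the new CH is not stereogenic.

**Compound list**

1 | (−)-caryophyllene oxide, (1R,4R,5R,9S)-4,5-epoxycaryophyll-8(15)-ene | C[C@@]12CC[C@@H]3[C@H](CC3(C)C)C(=C)CC[C@H]1O2 | starting material
2 | ozonide of 1 (spiro-1,2,4-trioxolane at C8, C8 configuration undefined) | C[C@@]12CC[C@@H]3[C@H](CC3(C)C)C4(OCOO4)CC[C@H]1O2 | intermediate (not isolated)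
3 | kobusone, (1R,4R,5R,9S)-4,5-epoxy-15-norcaryophyllan-8-one | C[C@@]12CC[C@@H]3[C@H](CC3(C)C)C(=O)CC[C@H]1O2 | intermediate
4 | allylmagnesium bromide | C=CC[Mg]Br | starting material
5 | (1R,4R,5R,8S,9S)-8-allyl-4,5-epoxy-15-norcaryophyllan-8-ol | C[C@@]12CC[C@@H]3[C@H](CC3(C)C)[C@@](O)(CC=C)CC[C@H]1O2 | intermediate
6 | (1R,3Z,5R,8S,9S)-8-allyl-15-norcaryophyll-3-ene-5,8-diol | C/C1=C/C[C@@H]2[C@H](CC2(C)C)[C@@](O)(CC=C)CC[C@H]1O | intermediate
7 | (1R,3Z,8S,9S)-8-allyl-8-hydroxy-15-norcaryophyll-3-en-5-one | C/C1=C/C[C@@H]2[C@H](CC2(C)C)[C@@](O)(CC=C)CCC1=O | intermediate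
8 | (1R,3Z,5S,8S,9S)-8-allyl-15-norcaryophyll-3-ene-5,8-diol | C/C1=C/C[C@@H]2[C@H](CC2(C)C)[C@@](O)(CC=C)CC[C@@H]1O | intermediate
9 | methyl vinyl ketone (but-3-en-2-one) | C=CC(C)=O | starting material
10 | (1R,3Z,5S,8S,9S)-8-[(2E)-4-oxopent-2-en-1-yl]-15-norcaryophyll-3-ene-5,8-diol | C/C1=C/C[C@@H]2[C@H](CC2(C)C)[C@@](O)(C/C=C/C(C)=O)CC[C@@H]1O | intermediate
11 | syncarpic acid, 2,2,4,4-tetramethylcyclohexane-1,3,5-trione (triketone tautomer) | CC1(C)C(=O)CC(=O)C(C)(C)C1=O | starting material
12 | Michael adduct: 2-substituted syncarpic acid (enol form) attached through C3' to C4' (4'R), with C8–OH and C5–OH free | C/C1=C/C[C@@H]2[C@H](CC2(C)C)[C@@](O)(C[C@H](CC(C)=O)C3=C(O)C(C)(C)C(=O)C(C)(C)C3=O)CC[C@@H]1O | intermediate (not isolated)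
13 | cyclic hemiketal of 12 (C8 oxygen added to C2'; C2' configuration undefined) | C/C1=C/C[C@@H]2[C@H](CC2(C)C)[C@]2(CC[C@@H]1O)C[C@H](CC(C)=O)C1=C(O)C(C)(C)C(=O)C(C)(C)C1(O)O2 | intermediate (not isolated)
14 | (1R,3Z,5S,8S,9S,4'R)-4'-(2-oxopropyl) analogue of the target | C/C1=C/C[C@@H]2[C@H](CC2(C)C)[C@]2(CC[C@@H]1O)C[C@H](CC(C)=O)C1=C(O2)C(C)(C)C(=O)C(C)(C)C1=O | intermediate
15 | methyltriphenylphosphonium bromide | C[P+](c1ccccc1)(c1ccccc1)c1ccccc1.[Br-] | starting material
16 | (1R,3Z,5S,8S,9S,4'S)-4'-(2-methylprop-2-en-1-yl) analogue of the target | C/C1=C/C[C@@H]2[C@H](CC2(C)C)[C@]2(CC[C@@H]1O)C[C@H](CC(C)=C)C1=C(O2)C(C)(C)C(=O)C(C)(C)C1=O | intermediate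
17 | Tomentodione P, (1R,3Z,5S,8S,9S,4'S) | C/C1=C/C[C@@H]2[C@H](CC2(C)C)[C@]2(CC[C@@H]1O)C[C@H](CC(C)C)C1=C(O2)C(C)(C)C(=O)C(C)(C)C1=O | target

**Step count and risks**

Total step count: 9. Longest linear sequence: 9 steps (1 to 17); compounds 4, 9, 11 and 15 are purchased.

Steps most likely to fail:

1. Step 7 (key step). What may go wrong: slow conjugate addition between two hindered partners; amine-triggered vinylogous retro-aldol cleavage of the C8–C15 bond back to the C8 ketone; weak facial control at C4'; or closure of the dione oxygen onto the side-chain ketone instead of the C8 hydroxyl onto C2'. Fallback (sets out from 5, comes back at 17): the same two bonds are made by a π-allyl route that has neither an iminium nor a side-chain ketone. Cross-metathesis of 5 with 2-methylbut-3-en-2-ol gives the (E)-allylic tertiary alcohol F1. Pd2(dba)3 with a chiral DACH-phenyl diphosphine and syncarpic acid then effects a dehydrative Tsuji–Trost allylation at the less substituted allyl terminus C4', followed in the same flask by PPTS-promoted cyclodehydration, to give the 2-methylprop-1-enyl epoxy-pyran F2. Hydrogen over Pd on carbon saturates the side-chain alkene while the epoxide still masks the ring alkene, giving the isobutyl epoxide F3. Et2Al(TMP) isomerizes the epoxide to the 5R allylic alcohol F4, Dess–Martin oxidation gives the enone F5, and Corey–Bakshi–Shibata reduction with the (R)-oxazaborolidine and catecholborane returns 17.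

2. Step 3. What may go wrong: proton removal from the C12 methyl instead of C3, which places the alkene exocyclic, or formation of the E ring alkene. Fallback (sets out from 5, comes back at 7): LiNEt2 in ether deliberately gives the exocyclic allylic alcohol F6, and Dess–Martin oxidation gives the exo-methylene enone F7. LiBH(s-Bu)3 at −78 °C reduces F7 in the conjugate sense to the α-methyl ketone F8, and dehydrogenation with 2-iodoxybenzoic acid (DMSO, 70 °C) on the more substituted side should install the endocyclic, thermodynamically preferred Z-enone 7.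

3. Step 2. What may go wrong: allyl delivery to the other face of the C8 carbonyl (the C8 epimer), or enolization of the ketone. Fallback (sets out from 1, comes back at 5): the same face preference is used to place oxygen, not carbon, on the accessible face. Buffered mCPBA (NaHCO3, CH2Cl2) epoxidizes the exocyclic alkene of 1 to the spiro-diepoxide F9, and CH2=CHMgBr with catalytic CuI opens only the spiro-epoxide at its CH2 terminus to give 5.

**Further compounds**

F1 | step 7 | (1R,4R,5R,8S,9S)-4,5-epoxy-8-[(2E)-4-hydroxy-4-methylpent-2-en-1-yl]-15-norcaryophyllan-8-ol | C[C@@]12CC[C@@H]3[C@H](CC3(C)C)[C@@](O)(C/C=C/C(C)(C)O)CC[C@H]1O2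
F2 | step 7 | pyran annulation product with the 4,5-epoxide intact and a 2-methylprop-1-enyl group at C4' (4'R) | C[C@@]12CC[C@@H]3[C@H](CC3(C)C)[C@]4(CC[C@H]1O2)C[C@H](C=C(C)C)C5=C(O4)C(C)(C)C(=O)C(C)(C)C5=O
F3 | step 7 | isobutyl pyran with the (4R,5R)-epoxide in place of the 3-ene-5-ol (4'S) | C[C@@]12CC[C@@H]3[C@H](CC3(C)C)[C@]4(CC[C@H]1O2)C[C@H](CC(C)C)C5=C(O4)C(C)(C)C(=O)C(C)(C)C5=O
F4 | step 7 | 5-epi-Tomentodione P (5R) | C/C1=C/C[C@@H]2[C@H](CC2(C)C)[C@]2(CC[C@H]1O)C[C@H](CC(C)C)C1=C(O2)C(C)(C)C(=O)C(C)(C)C1=O
F5 | step 7 | 5-oxo analogue of Tomentodione P (C5 ketone, 3Z) | C/C1=C/C[C@@H]2[C@H](CC2(C)C)[C@]2(CCC1=O)C[C@H](CC(C)C)C1=C(O2)C(C)(C)C(=O)C(C)(C)C1=O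
F6 | step 3 | (1R,5R,8S,9S)-8-allyl-15-norcaryophyll-4(12)-ene-5,8-diol | C=C1CC[C@@H]2[C@H](CC2(C)C)[C@@](O)(CC=C)CC[C@H]1O
F7 | step 3 | (1R,8S,9S)-8-allyl-8-hydroxy-15-norcaryophyll-4(12)-en-5-one | C=C1CC[C@@H]2[C@H](CC2(C)C)[C@@](O)(CC=C)CCC1=O
F8 | step 3 | (1R,8S,9S)-8-allyl-8-hydroxy-15-norcaryophyllan-5-one (C4 epimers) | CC1CC[C@@H]2[C@H](CC2(C)C)[C@@](O)(CC=C)CCC1=O
F9 | step 2 | (1R,4R,5R,8R,9S)-4,5:8,15-diepoxycaryophyllane | C[C@@]12CC[C@@H]3[C@H](CC3(C)C)[C@@]4(CO4)CC[C@H]1O2
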